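## Structural features

The target is a labdane: a trans-fused decalin (ring A = C1–C5 and C10, ring B = C5–C10) with an axial carboxylic acid (C19) and a methyl group (C18) on C4, the angular methyl C20 on C10, an exocyclic methylene (C8=C17) on ring B and, on C9, a five-carbon chain (C11–C15) with a methyl branch at C13 and a stearate on O15. Four stereocentres (C4, C5, C10, C9) are contiguous around the ring fusion; C4 and C10 are quaternary, and C19 and C20 stand 1,3-diaxial on the β face. The fifth stereocentre, C13, is separated from the ring by two methylene groups and must be set independently. The fragile groups are the 1,1-disubstituted alkene (acid can move it into the ring), the unhindered primary stearate (lost to hydroxide, hydride or organometallic reagents) and C9 once a C8 carbonyl stands next to it. The C19 carboxyl is neopentyl and axial, so an ordinary ester there is very hard to hydrolyse; the two carboxyl functions must therefore be unmasked by different mechanisms. The real difficulty is the pair of quaternary centres C4 and C10 in the correct relation to C5 and C9. The key step exploits the position of C10: it is flanked by C4 and C9, and if these are written as carbinol carbons and C5=C10 as an alkene, rings A and B become a C2-symmetric octalindiol. Its two homotopic allylic hydroxyl groups lie on one face of the tetrasubstituted alkene, so both can steer a methylene unit onto C5/C10, and either can later trigger its opening to the C20 methyl.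

## Logic of the disconnections

**C19 mask and O15–acyl bond.** 34 is traced to 33, in which C19 is a 2-(trimethylsilyl)ethyl ester, and 33 to 31 and 32 by cutting the O15–acyl bond. This removes the 18-carbon acyl group and lets the acylation run with no free acid present. The demand is that the last step frees a neopentyl axial acid without touching a primary ester or the alkene, which a mask opened at silicon allows.

**C8=C17.** 31 comes from its silyl ether 30, and 30 from 29 by cutting the C8=C17 double bond. The alkene is thereby exchanged for a ketone that makes C9 epimerisable towards its stable equatorial configuration. The forward step must methylenate a hindered, enolisable ketone.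

**C8–O and C9–H.** 29 comes from 28 by oxidation, and 28 from 26 by removing the C8–O and C9–H bonds as the elements of water across C8=C9. Two stereocentres disappear and C9 becomes sp2. The forward hydroboration must attack the α face, opposite C20.

**C9–C11.** 26 is cut at C9–C11 into 17 and 24 (through 25). This is the convergent cut: it separates the remote C13 centre into a small fragment and leaves a bicyclic core without a side chain. The demand is a cross-coupling at a vinyl triflate next to the quaternary C10.

**The chain fragment.** 24 is traced through 23, 22, 21 and 20 to 19 and 18 by functional-group changes at the two termini. No C–C bond is cut; the gain is that C13 becomes the prochiral centre of a symmetric diester. The forward demand is an enzyme that tells the two enantiotopic ester groups apart, and the correct order of terminus handling: the acid end becomes C15, the ester end C11.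

**The C9 handle.** 17 comes from 15 (C9–O triflate from the ketone), 15 from 14 and 14 from 13 by oxidation-level and protecting-group changes. This keeps C9 as a protected carbinol through the reductive steps. The demand is desilylation under conditions that spare the silylethyl ester.

**C4–C18 and C5–H.** 13 is cut at C4–C18 and C5–H to give 11 (through 12). Both remaining ring-A stereocentres are removed in one operation. The forward reductive methylation must protonate C5 and methylate C4 from the α face.

**C4–C19.** 11 is cut at C4–C19 to give 10. The carboxyl carbon is traded for an enol triflate, that is, for a ketone enolate of defined regiochemistry.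

**C5–C20 (reconnection).** 10 is traced through 9 to 8 by joining C20 back to C5. The quaternary methyl centre becomes a cyclopropane whose face is easy to control. The forward demand is cleavage of C5–C20 only, and capture of the enolate before it equilibrates.

**Differentiation of the two carbinols.** 8 comes from 7 by oxidation and 7 from 6 by monosilylation. Because the hydroxyl groups of 6 are homotopic, any monofunctionalisation gives one compound.

**C10–C20 and C5–C20 (key step).** 6 is cut at both bonds to C20 to give 5. One ring and two stereocentres are lost, and a C2-symmetric diol remains. The forward step needs one alkene face only.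

**The two carbinol C–H bonds.** 5 comes from 3 by twofold enantioselective carbonyl reduction, and 3 from 1 by dehydrogenation across the ring fusion. This ends in a cheap symmetric dione.

## Other disconnections considered

**Alternative 1:** The cut is through C4–C5 and C9–C10, opening both rings to the acyclic β-keto ester A1, a dihydrofarnesyl chain with C13 already in place and an 8-phenylmenthyl ester. In the forward step Mn(OAc)3 (trivalent manganese) would generate the C4 radical, two 6-endo additions would close rings A and B, and Cu(OAc)2 (divalent copper) would turn the C8 radical into the exocyclic alkene of A2.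
- In its favour: one step would make both rings, the four ring stereocentres and the methylene. The axial ester on C4 is the expected outcome, and C13 comes from the open chain.
- Against it here: A2 carries a C3 carbonyl that must be removed next to an isomerisable alkene. The 8-phenylmenthyl ester of a neopentyl axial acid resists cleavage and would probably need reduction and re-oxidation. The copper-mediated elimination can give ring alkenes as well, and the auxiliary controls the absolute sense only through the first C–C bond formation.
- Comparison: on step economy this alternative is the better one, probably by five steps or more. On C4 it is the equal of the chosen plan. It is also better in that it builds the rings, whereas the chosen plan starts from them. The chosen plan is better in that each centre is set by a separate, well-understood element and the acid is released easily.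

**Alternative 2:** The cut is through C8–C9 and C11–C12, back to A3, a cyclohexene bearing the C4=C5 enoate, a vinyl group on C10 and a β-diketone chain. In the forward step, light near 350 nm would add the C8=C12 enol across the vinyl group, and retro-aldol cleavage of the cyclobutanol would close ring B as the C8 ketone of A4.
- In its favour: ring B and the C8 carbonyl would arrive together, and C9 would be epimerisable next to that ketone, which is the equal of the chosen plan. A4 is an enoate of the same type as 11, so ring A would be finished identically (equal).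
- Against it here: A3 must already hold the quaternary C10 centre in enantiopure form, which is the problem the chosen key step solves. The enol and the alkene are tethered by four atoms, so a crossed adduct is a real risk, and the 1,4-diene in A3 may divert the excited state. A4 has two ketones to differentiate and lacks C14 and C15, so C13 would have to be created late on a flexible chain by reagent control alone.
- Comparison: the alternative is better in making ring B and the C8 ketone in one operation. It is worse on C10 and C13, and is unlikely to be shorter overall.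

**Alternative 3:** The cut is through C8–C9, back to the 2-bromoalkene A5, which already carries the complete side chain. In the forward step Bu3SnH and AIBN would give the C8 vinyl radical, which would add 6-exo to C9 and close ring B as A6.
- In its favour: the methylene would be in place at once, which is better than the chosen plan (three steps for the same result). The chain with C13 would be attached convergently, and ring A would be completed from A6 as in the chosen plan (equal).
- Against it here: A5 needs the quaternary C10 centre beforehand. C9 would be set under kinetic control against two similar substituents on C10 and could not be corrected afterwards, because no carbonyl flanks it. Vinyl radicals can also undergo hydrogen transfer or 7-endo closure, and tin residues must be removed.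
- Comparison: fewer steps after ring closure, but the route to A5 is probably as long as the route to 17, so the step count is roughly equal. The chosen plan is better on C9 and C10 control.

Key step: step 3

## Route

Remark: ring positions are given in labdane numbering, β being the face of the C20 methyl group; 1 is taken as the commercial mixture of ring-fusion isomers, which step 1 makes irrelevant; the esterase of step 13 is assumed to show its usual preference for the pro-S ester group of 3-methylglutarates.

Step 1
Reactants: 1 decahydronaphthalene-1,5-dione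
Product: 3 2,3,4,6,7,8-hexahydronaphthalene-1,5-dione, via 8a-bromodecalin-1,5-dione 2 (not isolated)
Conditions: Br2 (1.0 equiv), AcOH, 20 °C; then NaOAc (2.5 equiv), 50 °C
Reagents that add atoms: none
Why: Acid-catalysed α-bromination goes through the more substituted enol and places bromine on the ring-fusion carbon; this bromide is β to the second carbonyl and is lost by E1cB elimination to the conjugated tetrasubstituted ene-dione (bromination–dehydrobromination).

Step 2
Reactants: 3 2,3,4,6,7,8-hexahydronaphthalene-1,5-dione
Product: 5 (1S,5S)-1,2,3,4,5,6,7,8-octahydronaphthalene-1,5-diol, via (5S)-hydroxy enone 4 (not isolated)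
Conditions: (R)-2-methyl-CBS-oxazaborolidine [(3aR)-1-methyl-3,3-diphenyltetrahydro-1H,3H-pyrrolo[1,2-c][1,3,2]oxazaborole] (0.4 equiv), BH3·SMe2 (1.4 equiv), THF, −20 °C; MeOH
Reagents that add atoms: none
Why: Corey–Bakshi–Shibata reduction: each carbonyl binds the catalyst anti to its larger substituent, the alkene carbon, so the (R)-catalyst should give the S carbinol; the second reduction is under the same catalyst control, so a mismatched event ends in the separable meso diol and the C2 diol is enriched.

Step 3
Reactants: 5 (1S,5S)-1,2,3,4,5,6,7,8-octahydronaphthalene-1,5-diol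
Product: 6 (1S,4aR,5S,8aR)-octahydro-4a,8a-methanonaphthalene-1,5-diol
Conditions: Et2Zn (5 equiv), CH2I2 (10 equiv), CH2Cl2, 0 °C → rt
Reagents that add atoms: diiodomethane, ICI
Why: Hydroxyl-directed Simmons–Smith cyclopropanation in the Furukawa variant: Et2Zn converts both hydroxyl groups into zinc alkoxides and with CH2I2 gives the ethyl(iodomethyl)zinc carbenoid. The carbenoid is held by an alkoxide oxygen and passes CH2 to the C5=C10 π bond through a butterfly-type transition state in which C10–C20 and C5–C20 form together while iodide moves to zinc. The closest known reaction type is the directed cyclopropanation of Δ9,10-octalin-1-ols and other cyclic allylic alcohols. The three-membered ring is closed by this concerted [2+1] methylene transfer, not by a stepwise exo or endo closure, so the addition is stereospecifically syn. The new stereocentres C5 and C10 are controlled by the carbinol centres C4 and C9 from step 2: both oxygens lie on the β face, so CH2 must arrive there, which gives C10 the configuration of the target. The only selectivity needed is between the two alkene faces, and it is matched because both directing groups sit on the same face; there is one alkene, and the C2 axis is kept, so one product is expected. The tetrasubstituted alkene is electron-rich, which suits the electrophilic carbenoid, and intramolecular delivery offsets its hindrance.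

Step 4
Reactants: 6 (1S,4aR,5S,8aR)-octahydro-4a,8a-methanonaphthalene-1,5-diol
Product: 7 (1S,4aR,5S,8aR)-5-(tert-butyldimethylsilyloxy)octahydro-4a,8a-methanonaphthalen-1-ol
Conditions: NaH (1.0 equiv), THF, 0 °C → rt; TBSCl (1.0 equiv)
Reagents that add atoms: tert-butyldimethylsilyl chloride, CC(C)(C)[Si](C)(C)Cl
Why: O-Silylation of the monosodium alkoxide of a symmetric diol; the hydroxyl groups are homotopic, so only one monoether can form, and unreacted 6 or any bis-ether can be recycled.

Step 5
Reactants: 7 (1S,4aR,5S,8aR)-5-(tert-butyldimethylsilyloxy)octahydro-4a,8a-methanonaphthalen-1-ol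
Product: 8 (4aR,5S,8aR)-5-(tert-butyldimethylsilyloxy)hexahydro-4a,8a-methanonaphthalen-1(2H)-one
Conditions: Pr4N[RuO4] (5 mol %), NMO (1.5 equiv), 4 Å MS, CH2Cl2, rt
Reagents that add atoms: none
Why: Ley–Griffith oxidation turns the secondary cyclopropylcarbinol into the C4 ketone under neutral conditions, so neither the cyclopropane nor the silyl ether should be touched.

Step 6
Reactants: 8 (4aR,5S,8aR)-5-(tert-butyldimethylsilyloxy)hexahydro-4a,8a-methanonaphthalen-1(2H)-one
Product: 10 (4aS,5S)-5-(tert-butyldimethylsilyloxy)-4a-methyl-2,3,4,4a,5,6,7,8-octahydronaphthalen-1-yl trifluoromethanesulfonate, via lithium enolate 9 (not isolated)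
Conditions: Li (2.2 equiv), t-BuOH (1.0 equiv), NH3(l)/THF, −78 °C; NH3 removed; PhNTf2 (1.5 equiv), THF, −78 → 0 °C; aq. NH4Cl
Reagents that add atoms: N-phenylbis(trifluoromethanesulfonimide), O=S(=O)(N(c1ccccc1)S(=O)(=O)C(F)(F)F)C(F)(F)F
Why: Dissolving-metal cleavage of a conjugated cyclopropyl ketone: the ketyl opens C5–C20, the bond outside ring A that overlaps the carbonyl π system, leaving C20 as the methyl on C10 and a regiodefined C4=C5 lithium enolate; enolate O-triflation with PhNTf2 then fixes the double-bond position, and C10 keeps the configuration from step 3.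

Step 7
Reactants: 10 (4aS,5S)-5-(tert-butyldimethylsilyloxy)-4a-methyl-2,3,4,4a,5,6,7,8-octahydronaphthalen-1-yl trifluoromethanesulfonate
Product: 11 2-(trimethylsilyl)ethyl (4aS,5S)-5-(tert-butyldimethylsilyloxy)-4a-methyl-2,3,4,4a,5,6,7,8-octahydronaphthalene-1-carboxylate
Conditions: Pd(OAc)2 (10 mol %), PPh3 (20 mol %), CO (1 atm), Me3SiCH2CH2OH (10 equiv), Et3N (2 equiv), DMF, 70 °C
Reagents that add atoms: carbon monoxide, [C-]#[O+]; 2-(trimethylsilyl)ethanol, C[Si](C)(C)CCO
Why: Palladium-catalysed alkoxycarbonylation of an enol triflate: oxidative addition to zerovalent palladium, CO insertion and alcoholysis of the acylpalladium put C19 on C4 as an α,β-unsaturated ester; the silylethyl ester is chosen so that the hindered acid can be freed at the end by fluoride.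

Step 8
Reactants: 11 2-(trimethylsilyl)ethyl (4aS,5S)-5-(tert-butyldimethylsilyloxy)-4a-methyl-2,3,4,4a,5,6,7,8-octahydronaphthalene-1-carboxylate
Product: 13 2-(trimethylsilyl)ethyl (1S,4aS,5S,8aR)-5-(tert-butyldimethylsilyloxy)-1,4a-dimethyldecahydronaphthalene-1-carboxylate, via lithium ester enolate 12 (not isolated)
Conditions: Li (2.5 equiv), t-BuOH (1.0 equiv), NH3(l)/THF, −78 °C; MeI (10 equiv), −78 → −33 °C; aq. NH4Cl
Reagents that add atoms: iodomethane, CI
Why: Reductive alkylation of an α,β-unsaturated ester: protonation at C5 on the α face (axial, anti to C20) should give the trans ring fusion, and the exocyclic ester enolate is then methylated on the α face, away from the 1,3-diaxial C20 methyl, so that C18 becomes equatorial and the ester (C19) axial and β.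

Step 9
Reactants: 13 2-(trimethylsilyl)ethyl (1S,4aS,5S,8aR)-5-(tert-butyldimethylsilyloxy)-1,4a-dimethyldecahydronaphthalene-1-carboxylate
Product: 14 2-(trimethylsilyl)ethyl (1S,4aS,5S,8aR)-5-hydroxy-1,4a-dimethyldecahydronaphthalene-1-carboxylate
Conditions: HF (48 % aq.), MeCN, rt
Reagents that add atoms: none
Why: Acidic fluoride desilylation: aqueous HF cleaves the Si–O bond of the secondary silyl ether, whereas the C–Si bond of the silylethyl ester needs fluoride anion and should remain.

Step 10
Reactants: 14 2-(trimethylsilyl)ethyl (1S,4aS,5S,8aR)-5-hydroxy-1,4a-dimethyldecahydronaphthalene-1-carboxylate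
Product: 15 2-(trimethylsilyl)ethyl (1S,4aS,8aR)-1,4a-dimethyl-5-oxodecahydronaphthalene-1-carboxylate
Conditions: Pr4N[RuO4] (5 mol %), NMO (1.5 equiv), 4 Å MS, CH2Cl2, rt
Reagents that add atoms: none
Why: Ley–Griffith oxidation of the equatorial secondary alcohol gives the C9 ketone; C4 is quaternary, so the ester cannot enolise.

Step 11
Reactants: 15 2-(trimethylsilyl)ethyl (1S,4aS,8aR)-1,4a-dimethyl-5-oxodecahydronaphthalene-1-carboxylate
Product: 17 2-(trimethylsilyl)ethyl (1S,4aS,8aR)-1,4a-dimethyl-5-(trifluoromethanesulfonyloxy)-1,2,3,4,4a,7,8,8a-octahydronaphthalene-1-carboxylate, via potassium enolate 16 (not isolated)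
Conditions: KN(SiMe3)2 (1.2 equiv), THF, −78 °C; PhNTf2 (1.3 equiv), −78 → 0 °C; aq. NH4Cl
Reagents that add atoms: N-phenylbis(trifluoromethanesulfonimide), O=S(=O)(N(c1ccccc1)S(=O)(=O)C(F)(F)F)C(F)(F)F
Why: Enolate O-triflation: C10 is quaternary, so deprotonation is possible only at C8 and the C8=C9 enol triflate is the single regioisomer.

Step 12
Reactants: 18 3-methylglutaric anhydride
Product: 19 dimethyl 3-methylpentanedioate
Conditions: MeOH, H2SO4 (cat.), reflux
Reagents that add atoms: methanol, CO
Why: Ring-opening Fischer esterification gives the achiral diester that serves as the enzyme substrate.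

Step 13
Reactants: 19 dimethyl 3-methylpentanedioate
Product: 20 (3R)-5-methoxy-3-methyl-5-oxopentanoic acid
Conditions: pig liver esterase, 0.1 M phosphate buffer (pH 7)–MeOH (4:1), −10 °C, 1 M NaOH (pH-stat, 1.0 equiv); HCl to pH 2
Reagents that add atoms: water, O
Why: Enzymatic desymmetrisation: the esterase hydrolyses one of the two enantiotopic ester groups, and for the 3-methyl diester the pro-S group is expected to react, giving the R half-ester and thereby setting C13.

Step 14
Reactants: 20 (3R)-5-methoxy-3-methyl-5-oxopentanoic acid
Product: 21 methyl (3R)-5-hydroxy-3-methylpentanoate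
Conditions: BH3·SMe2 (1.1 equiv), THF, 0 °C → rt; MeOH
Reagents that add atoms: none
Why: Chemoselective borane reduction of the carboxylic acid, through its acyloxyborane, beside the methyl ester; the crude alcohol is silylated at once to forestall lactonisation.

Step 15
Reactants: 21 methyl (3R)-5-hydroxy-3-methylpentanoate
Product: 22 methyl (3R)-5-(tert-butyldimethylsilyloxy)-3-methylpentanoate
Conditions: TBSCl (1.2 equiv), imidazole (2.5 equiv), DMF, rt
Reagents that add atoms: tert-butyldimethylsilyl chloride, CC(C)(C)[Si](C)(C)Cl
Why: Imidazole-mediated silylation of the primary alcohol, whose oxygen becomes O15.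

Step 16
Reactants: 22 methyl (3R)-5-(tert-butyldimethylsilyloxy)-3-methylpentanoate
Product: 23 (3S)-5-(tert-butyldimethylsilyloxy)-3-methylpentan-1-ol
Conditions: LiAlH4 (1.0 equiv), Et2O, 0 °C
Reagents that add atoms: none
Why: Hydride reduction of the ester gives the primary alcohol at the future C11; the descriptor changes only because the priorities change.

Step 17
Reactants: 23 (3S)-5-(tert-butyldimethylsilyloxy)-3-methylpentan-1-ol
Product: 24 (3R)-tert-butyl[(5-iodo-3-methylpentyl)oxy]dimethylsilane
Conditions: I2 (1.2 equiv), PPh3 (1.2 equiv), imidazole (1.5 equiv), CH2Cl2, 0 °C → rt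
Reagents that add atoms: iodine, II
Why: Appel-type iodination: iodide displaces the oxyphosphonium group at the primary carbon by SN2, and the stereocentre is not involved.

Step 18
Reactants: 24 (3R)-tert-butyl[(5-iodo-3-methylpentyl)oxy]dimethylsilane; 17 2-(trimethylsilyl)ethyl (1S,4aS,8aR)-1,4a-dimethyl-5-(trifluoromethanesulfonyloxy)-1,2,3,4,4a,7,8,8a-octahydronaphthalene-1-carboxylate
Product: 26 2-(trimethylsilyl)ethyl (4S,5R,10S,13S)-15-(tert-butyldimethylsilyloxy)-17-norlabd-8-en-19-oate, via alkylzinc iodide 25 (not isolated)
Conditions: 24, Zn dust (2 equiv), I2 (5 mol %), DMA, 40 °C; then 17, Pd(PPh3)4 (5 mol %), LiCl (2 equiv), THF, 55 °C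
Reagents that add atoms: none
Why: Negishi cross-coupling: zinc inserts into the primary C–I bond, the alkylzinc iodide transmetalates to the alkenylpalladium species formed by oxidative addition of 17 to zerovalent palladium, and reductive elimination forms C9–C11; the silyl ether and the hindered ester are inert to the zinc reagent.

Step 19
Reactants: 26 2-(trimethylsilyl)ethyl (4S,5R,10S,13S)-15-(tert-butyldimethylsilyloxy)-17-norlabd-8-en-19-oate
Product: 28 2-(trimethylsilyl)ethyl (4S,5R,8R,9R,10S,13S)-15-(tert-butyldimethylsilyloxy)-8-hydroxy-17-norlabdan-19-oate (8α-OH, 9α-H), via C8 alkylborane 27 (not isolated)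
Conditions: BH3·THF (3 equiv), THF, 0 °C → rt; NaOH (3 M), H2O2 (30 %), 0 °C → rt
Reagents that add atoms: hydrogen peroxide, OO
Why: Hydroboration–oxidation: boron adds to the less substituted C8 and hydrogen to C9, syn and on the α face opposite the axial C20 methyl, so H9 is α and the chain β; oxidation with retention gives the equatorial 8α alcohol.

Step 20
Reactants: 28 2-(trimethylsilyl)ethyl (4S,5R,8R,9R,10S,13S)-15-(tert-butyldimethylsilyloxy)-8-hydroxy-17-norlabdan-19-oate
Product: 29 2-(trimethylsilyl)ethyl (4S,5R,9R,10S,13S)-15-(tert-butyldimethylsilyloxy)-8-oxo-17-norlabdan-19-oate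
Conditions: Pr4N[RuO4] (5 mol %), NMO (1.5 equiv), 4 Å MS, CH2Cl2, rt
Reagents that add atoms: none
Why: Ley–Griffith oxidation gives the C8 ketone; the C9 chain is already equatorial, the thermodynamically preferred arrangement, so enolisation cannot erode it.

Step 21
Reactants: 29 2-(trimethylsilyl)ethyl (4S,5R,9R,10S,13S)-15-(tert-butyldimethylsilyloxy)-8-oxo-17-norlabdan-19-oate
Product: 30 2-(trimethylsilyl)ethyl (4S,5R,9S,10R,13S)-15-(tert-butyldimethylsilyloxy)labd-8(17)-en-19-oate
Conditions: Ph3PCH3Br (4 equiv), KOtBu (3.8 equiv), THF, 0 → 50 °C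
Reagents that add atoms: methyltriphenylphosphonium bromide, C[P+](c1ccccc1)(c1ccccc1)c1ccccc1.[Br-]
Why: Wittig methylenation with methylidenetriphenylphosphorane installs C17 as the exocyclic alkene; any epimerisation at C9 by the basic ylide returns to the equatorial chain.

Step 22
Reactants: 30 2-(trimethylsilyl)ethyl (4S,5R,9S,10R,13S)-15-(tert-butyldimethylsilyloxy)labd-8(17)-en-19-oate
Product: 31 2-(trimethylsilyl)ethyl (4S,5R,9S,10R,13S)-15-hydroxylabd-8(17)-en-19-oate
Conditions: (1S)-10-camphorsulfonic acid (10 mol %), MeOH–CH2Cl2 (1:1), 0 °C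
Reagents that add atoms: none
Why: Acid-catalysed methanolysis of the primary silyl ether; the silylethyl ester and the 1,1-disubstituted alkene should tolerate catalytic sulfonic acid at 0 °C.

Step 23
Reactants: 31 2-(trimethylsilyl)ethyl (4S,5R,9S,10R,13S)-15-hydroxylabd-8(17)-en-19-oate; 32 stearoyl chloride
Product: 33 2-(trimethylsilyl)ethyl (4S,5R,9S,10R,13S)-15-(octadecanoyloxy)labd-8(17)-en-19-oate
Conditions: pyridine (3 equiv), 4-(dimethylamino)pyridine (10 mol %), CH2Cl2, 0 °C → rt
Reagents that add atoms: none
Why: Nucleophile-catalysed acylation of the only free hydroxyl group by the acid chloride; C19 is still masked, so no mixed anhydride can form.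

Step 24
Reactants: 33 2-(trimethylsilyl)ethyl (4S,5R,9S,10R,13S)-15-(octadecanoyloxy)labd-8(17)-en-19-oate
Product: 34 (4S,5R,9S,10R,13S)-15-(octadecanoyloxy)labd-8(17)-en-19-oic acid (CNP0298278.1)
Conditions: Bu4NF (3 equiv), THF, 0 °C → rt; 0.5 M HCl (work-up)
Reagents that add atoms: none
Why: Fluoride-induced β-elimination of the 2-(trimethylsilyl)ethyl ester (loss of fluorotrimethylsilane and ethene) frees the hindered C19 acid by attack at the remote silicon and not at a carbonyl, so the stearate should remain.

## Compound list

1 | decahydronaphthalene-1,5-dione (mixture of ring-fusion isomers) | O=C1CCCC2C1CCCC2=O | starting material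
2 | 8a-bromooctahydronaphthalene-1,5(2H,6H)-dione (not isolated) | O=C1CCCC2C1(Br)CCCC2=O | intermediate
3 | 2,3,4,6,7,8-hexahydronaphthalene-1,5-dione | O=C1CCCC2=C1CCCC2=O | intermediate
4 | (5S)-5-hydroxy-3,4,5,6,7,8-hexahydronaphthalen-1(2H)-one, present as its borate (not isolated) | O=C1CCCC2=C1CCC[C@@H]2O | intermediate
5 | (1S,5S)-1,2,3,4,5,6,7,8-octahydronaphthalene-1,5-diol | O[C@H]1CCCC2=C1CCC[C@@H]2O | intermediate
6 | (1S,4aR,5S,8aR)-octahydro-4a,8a-methanonaphthalene-1,5-diol | O[C@H]1CCC[C@@]23C[C@@]12CCC[C@@H]3O | intermediate
7 | (1S,4aR,5S,8aR)-5-(tert-butyldimethylsilyloxy)octahydro-4a,8a-methanonaphthalen-1-ol | O[C@H]1CCC[C@@]23C[C@@]12CCC[C@@H]3O[Si](C)(C)C(C)(C)C | intermediate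
8 | (4aR,5S,8aR)-5-(tert-butyldimethylsilyloxy)hexahydro-4a,8a-methanonaphthalen-1(2H)-one | O=C1CCC[C@@]23C[C@@]12CCC[C@@H]3O[Si](C)(C)C(C)(C)C | intermediate
9 | lithium (4aS,5S)-5-(tert-butyldimethylsilyloxy)-4a-methyl-2,3,4,4a,5,6,7,8-octahydronaphthalen-1-olate (not isolated) | [Li]OC1=C2CCC[C@H](O[Si](C)(C)C(C)(C)C)[C@@]2(C)CCC1 | intermediate
10 | (4aS,5S)-5-(tert-butyldimethylsilyloxy)-4a-methyl-2,3,4,4a,5,6,7,8-octahydronaphthalen-1-yl trifluoromethanesulfonate | FC(F)(F)S(=O)(=O)OC1=C2CCC[C@H](O[Si](C)(C)C(C)(C)C)[C@@]2(C)CCC1 | intermediate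
11 | 2-(trimethylsilyl)ethyl (4aS,5S)-5-(tert-butyldimethylsilyloxy)-4a-methyl-2,3,4,4a,5,6,7,8-octahydronaphthalene-1-carboxylate | C[Si](C)(C)CCOC(=O)C1=C2CCC[C@H](O[Si](C)(C)C(C)(C)C)[C@@]2(C)CCC1 | intermediate
12 | lithium ester enolate of 13 lacking C18: lithium [(4aS,5S,8aR)-5-(tert-butyldimethylsilyloxy)-4a-methyloctahydronaphthalen-1(2H)-ylidene][2-(trimethylsilyl)ethoxy]methanolate (not isolated) | [Li]OC(OCC[Si](C)(C)C)=C1CCC[C@]2(C)[C@@H](O[Si](C)(C)C(C)(C)C)CCC[C@@H]12 | intermediate
13 | 2-(trimethylsilyl)ethyl (1S,4aS,5S,8aR)-5-(tert-butyldimethylsilyloxy)-1,4a-dimethyldecahydronaphthalene-1-carboxylate | C[Si](C)(C)CCOC(=O)[C@@]1(C)CCC[C@]2(C)[C@@H](O[Si](C)(C)C(C)(C)C)CCC[C@@H]12 | intermediate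
14 | 2-(trimethylsilyl)ethyl (1S,4aS,5S,8aR)-5-hydroxy-1,4a-dimethyldecahydronaphthalene-1-carboxylate | C[Si](C)(C)CCOC(=O)[C@@]1(C)CCC[C@]2(C)[C@@H](O)CCC[C@@H]12 | intermediate
15 | 2-(trimethylsilyl)ethyl (1S,4aS,8aR)-1,4a-dimethyl-5-oxodecahydronaphthalene-1-carboxylate | C[Si](C)(C)CCOC(=O)[C@@]1(C)CCC[C@]2(C)C(=O)CCC[C@@H]12 | intermediate
16 | potassium C8=C9 enolate of 15 (not isolated) | C[Si](C)(C)CCOC(=O)[C@@]1(C)CCC[C@]2(C)C(O[K])=CCC[C@@H]12 | intermediate
17 | 2-(trimethylsilyl)ethyl (1S,4aS,8aR)-1,4a-dimethyl-5-(trifluoromethanesulfonyloxy)-1,2,3,4,4a,7,8,8a-octahydronaphthalene-1-carboxylate | C[Si](C)(C)CCOC(=O)[C@@]1(C)CCC[C@]2(C)C(OS(=O)(=O)C(F)(F)F)=CCC[C@@H]12 | intermediate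
18 | 3-methylglutaric anhydride | CC1CC(=O)OC(=O)C1 | starting material
19 | dimethyl 3-methylpentanedioate | COC(=O)CC(C)CC(=O)OC | intermediate
20 | (3R)-5-methoxy-3-methyl-5-oxopentanoic acid | COC(=O)C[C@H](C)CC(=O)O | intermediate
21 | methyl (3R)-5-hydroxy-3-methylpentanoate | COC(=O)C[C@H](C)CCO | intermediate
22 | methyl (3R)-5-(tert-butyldimethylsilyloxy)-3-methylpentanoate | COC(=O)C[C@H](C)CCO[Si](C)(C)C(C)(C)C | intermediate
23 | (3S)-5-(tert-butyldimethylsilyloxy)-3-methylpentan-1-ol | OCC[C@H](C)CCO[Si](C)(C)C(C)(C)C | intermediate
24 | (3R)-tert-butyl[(5-iodo-3-methylpentyl)oxy]dimethylsilane | ICC[C@H](C)CCO[Si](C)(C)C(C)(C)C | intermediate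
25 | [(3R)-5-(tert-butyldimethylsilyloxy)-3-methylpentyl]zinc iodide (not isolated) | I[Zn]CC[C@H](C)CCO[Si](C)(C)C(C)(C)C | intermediate
26 | 2-(trimethylsilyl)ethyl (4S,5R,10S,13S)-15-(tert-butyldimethylsilyloxy)-17-norlabd-8-en-19-oate | C[Si](C)(C)CCOC(=O)[C@@]1(C)CCC[C@]2(C)C(CC[C@H](C)CCO[Si](C)(C)C(C)(C)C)=CCC[C@@H]12 | intermediate
27 | 8α-boranyl, 9α-H adduct of 26 (C8 alkylborane, not isolated) | C[Si](C)(C)CCOC(=O)[C@@]1(C)CCC[C@]2(C)[C@@H](CC[C@H](C)CCO[Si](C)(C)C(C)(C)C)[C@H]([BH2])CC[C@@H]12 | intermediate
28 | 2-(trimethylsilyl)ethyl (4S,5R,8R,9R,10S,13S)-15-(tert-butyldimethylsilyloxy)-8-hydroxy-17-norlabdan-19-oate (8α-OH, 9α-H) | C[Si](C)(C)CCOC(=O)[C@@]1(C)CCC[C@]2(C)[C@@H](CC[C@H](C)CCO[Si](C)(C)C(C)(C)C)[C@H](O)CC[C@@H]12 | intermediate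
29 | 2-(trimethylsilyl)ethyl (4S,5R,9R,10S,13S)-15-(tert-butyldimethylsilyloxy)-8-oxo-17-norlabdan-19-oate | C[Si](C)(C)CCOC(=O)[C@@]1(C)CCC[C@]2(C)[C@@H](CC[C@H](C)CCO[Si](C)(C)C(C)(C)C)C(=O)CC[C@@H]12 | intermediate
30 | 2-(trimethylsilyl)ethyl (4S,5R,9S,10R,13S)-15-(tert-butyldimethylsilyloxy)labd-8(17)-en-19-oate | C[Si](C)(C)CCOC(=O)[C@@]1(C)CCC[C@]2(C)[C@@H](CC[C@H](C)CCO[Si](C)(C)C(C)(C)C)C(=C)CC[C@@H]12 | intermediate
31 | 2-(trimethylsilyl)ethyl (4S,5R,9S,10R,13S)-15-hydroxylabd-8(17)-en-19-oate | C[Si](C)(C)CCOC(=O)[C@@]1(C)CCC[C@]2(C)[C@@H](CC[C@H](C)CCO)C(=C)CC[C@@H]12 | intermediate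
32 | stearoyl chloride (octadecanoyl chloride) | CCCCCCCCCCCCCCCCCC(=O)Cl | starting material
33 | 2-(trimethylsilyl)ethyl (4S,5R,9S,10R,13S)-15-(octadecanoyloxy)labd-8(17)-en-19-oate | C[Si](C)(C)CCOC(=O)[C@@]1(C)CCC[C@]2(C)[C@@H](CC[C@H](C)CCOC(=O)CCCCCCCCCCCCCCCCC)C(=C)CC[C@@H]12 | intermediate
34 | (4S,5R,9S,10R,13S)-15-(octadecanoyloxy)labd-8(17)-en-19-oic acid (CNP0298278.1) | C=C1CC[C@@H]2[C@](C)(CCC[C@]2(C)C(=O)O)[C@H]1CC[C@H](C)CCOC(=O)CCCCCCCCCCCCCCCCC | target

## Step count and least certain steps

Total: 24 steps. Longest linear sequence: 18 steps (steps 1–11 and 18–24, from 1). The chain fragment takes 6 steps (12–17) and joins at step 18.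

**Step 3 (key step).** The methylene transfer may stall, because the zinc bis-alkoxide of a rigid diol can aggregate and precipitate and the alkene is tetrasubstituted; prolonged exposure to excess carbenoid can also methylate oxygen. Face selectivity itself is not at risk, since both directing groups share one face. Fallback: setting out from 5, the diol is monosilylated first (NaH, TBSCl, THF) to (1S,5S)-5-(tert-butyldimethylsilyloxy)-1,2,3,4,5,6,7,8-octahydronaphthalen-1-ol F1. This soluble monoether is cyclopropanated under the direction of its single free hydroxyl group (Et2Zn, CH2I2), and the sequence rejoins the route at 7. This removes the bis-alkoxide and merges two steps into a different order.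

**Step 2.** The doubly activated alkene of 3 may be reduced in the conjugate sense or hydroborated, and imperfect control in the first reduction would increase the meso diol. Fallback: setting out from 3, a non-selective Luche reduction (NaBH4, CeCl3·7H2O, MeOH) gives 1,2,3,4,5,6,7,8-octahydronaphthalene-1,5-diol as a mixture of racemic and meso forms F2. Lipase-catalysed acylation (Burkholderia cepacia lipase, vinyl acetate) is then expected, by the usual size rule, to acylate R carbinol centres only. The enantiomer becomes (1R,5R)-1,2,3,4,5,6,7,8-octahydronaphthalene-1,5-diyl diacetate F3, the meso diol becomes (1R,5S)-5-hydroxy-1,2,3,4,5,6,7,8-octahydronaphthalen-1-yl acetate F4, and the untouched diol is 5, where the route is rejoined after chromatography.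

**Step 6.** The enolate may be protonated or may exchange protons before it is sulfonylated, which would lose the regiochemistry, and basic lithium salts left from the reduction may consume PhNTf2. Over-reduction of the ketone is also possible if protonation precedes the second electron transfer. Fallback: setting out from 8, the same reductive opening is quenched with Me3SiCl/Et3N to give [(4aS,5S)-5-(tert-butyldimethylsilyloxy)-4a-methyl-2,3,4,4a,5,6,7,8-octahydronaphthalen-1-yl]oxytrimethylsilane F5, which is isolated. MeLi in THF then regenerates the salt-free lithium enolate 9, and PhNTf2 gives 10, where the route is rejoined.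

**Step 8.** The ester enolate may be protonated instead of methylated, the ester may be over-reduced, or C5 may be protonated without full face control; these are the two stereocentres that cannot be corrected later. Fallback: setting out from 11, reduction alone (Li, NH3, t-BuOH, then NH4Cl) gives 2-(trimethylsilyl)ethyl (4aS,5S,8aS)-5-(tert-butyldimethylsilyloxy)-4a-methyldecahydronaphthalene-1-carboxylate F6 as a mixture of C4 epimers. This allows the ring fusion to be checked and purified. Separate enolate alkylation (LiN(iPr)2, THF, −78 °C; MeI) then erases C4 and methylates on the α face to give 13, where the route is rejoined.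

**Step 18.** Oxidative addition and transmetalation at a triflate beside the quaternary C10 may be slow, so that β-hydride elimination of the alkyl group, reduction of the triflate or its hydrolysis compete. Fallback: setting out from 24, iodine–lithium exchange (t-BuLi, Et2O, −78 °C) and capture with 9-methoxy-9-borabicyclo[3.3.1]nonane give lithium B-methoxy-B-[(3S)-5-(tert-butyldimethylsilyloxy)-3-methylpentyl]-9-borabicyclo[3.3.1]nonan-9-uide F7. This borate is coupled with 17 in a B-alkyl Suzuki–Miyaura reaction (PdCl2(dppf), K3PO4, DMF–H2O) to give 26, where the route is rejoined.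

**Step 19.** Hydroboration of a trisubstituted alkene between a quaternary carbon and a branched chain may be sluggish, and the forcing conditions then needed may start to reduce the ester. Attack on the β face is less serious, because C9 can be equilibrated at the stage of 29. Fallback: setting out from 26, dihydroxylation on the α face (OsO4, NMO) gives 2-(trimethylsilyl)ethyl (13S)-15-(tert-butyldimethylsilyloxy)-8α,9α-dihydroxy-17-norlabdan-19-oate F8. Oxidation of its secondary hydroxyl group gives 2-(trimethylsilyl)ethyl (13S)-15-(tert-butyldimethylsilyloxy)-9α-hydroxy-8-oxo-17-norlabdan-19-oate F9. Reductive removal of the α-hydroxyl group with SmI2 (THF–MeOH), followed by protonation of the enolate to the equatorial chain, gives 29, where the route is rejoined.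

## Further compounds

F1 | step 3 | (1S,5S)-5-(tert-butyldimethylsilyloxy)-1,2,3,4,5,6,7,8-octahydronaphthalen-1-ol | O[C@H]1CCCC2=C1CCC[C@@H]2O[Si](C)(C)C(C)(C)C
F2 | step 2 | 1,2,3,4,5,6,7,8-octahydronaphthalene-1,5-diol, mixture of racemic and meso forms | OC1CCCC2=C1CCCC2O
F3 | step 2 | (1R,5R)-1,2,3,4,5,6,7,8-octahydronaphthalene-1,5-diyl diacetate | CC(=O)O[C@@H]1CCCC2=C1CCC[C@H]2OC(C)=O
F4 | step 2 | (1R,5S)-5-hydroxy-1,2,3,4,5,6,7,8-octahydronaphthalen-1-yl acetate | CC(=O)O[C@@H]1CCCC2=C1CCC[C@@H]2O
F5 | step 6 | [(4aS,5S)-5-(tert-butyldimethylsilyloxy)-4a-methyl-2,3,4,4a,5,6,7,8-octahydronaphthalen-1-yl]oxytrimethylsilane | C[Si](C)(C)OC1=C2CCC[C@H](O[Si](C)(C)C(C)(C)C)[C@@]2(C)CCC1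
F6 | step 8 | 2-(trimethylsilyl)ethyl (4aS,5S,8aS)-5-(tert-butyldimethylsilyloxy)-4a-methyldecahydronaphthalene-1-carboxylate, mixture of C1 epimers | C[Si](C)(C)CCOC(=O)C1CCC[C@]2(C)[C@@H](O[Si](C)(C)C(C)(C)C)CCC[C@@H]12
F7 | step 18 | lithium B-methoxy-B-[(3S)-5-(tert-butyldimethylsilyloxy)-3-methylpentyl]-9-borabicyclo[3.3.1]nonan-9-uide | [Li+].CO[B-]1(CC[C@H](C)CCO[Si](C)(C)C(C)(C)C)C2CCCC1CCC2
F8 | step 19 | 2-(trimethylsilyl)ethyl (13S)-15-(tert-butyldimethylsilyloxy)-8α,9α-dihydroxy-17-norlabdan-19-oate (C4, C5, C10 as in 29) | C[Si](C)(C)CCOC(=O)[C@@]1(C)CCC[C@]2(C)[C@@](O)(CC[C@H](C)CCO[Si](C)(C)C(C)(C)C)[C@H](O)CC[C@@H]12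
F9 | step 19 | 2-(trimethylsilyl)ethyl (13S)-15-(tert-butyldimethylsilyloxy)-9α-hydroxy-8-oxo-17-norlabdan-19-oate (C4, C5, C10 as in 29) | C[Si](C)(C)CCOC(=O)[C@@]1(C)CCC[C@]2(C)[C@@](O)(CC[C@H](C)CCO[Si](C)(C)C(C)(C)C)C(=O)CC[C@@H]12
A1 | alternative 1 | (1R,2S,5R)-8-phenylmenthyl (6E,10E,14S)-16-(tert-butyldiphenylsilyloxy)-2,6,10,14-tetramethyl-3-oxohexadeca-6,10-dienoate | CC(C(=O)CC/C(C)=C/CC/C(C)=C/CC[C@H](C)CCO[Si](c1ccccc1)(c1ccccc1)C(C)(C)C)C(=O)O[C@@H]1C[C@H](C)CC[C@H]1C(C)(C)c1ccccc1
A2 | alternative 1 | (1R,2S,5R)-8-phenylmenthyl 15-(tert-butyldiphenylsilyloxy)-3-oxolabd-8(17)-en-19-oate | C=C1CC[C@@H]2[C@](C)(CCC(=O)[C@]2(C)C(=O)O[C@@H]3C[C@H](C)CC[C@H]3C(C)(C)c4ccccc4)[C@H]1CC[C@H](C)CCO[Si](c5ccccc5)(c6ccccc6)C(C)(C)C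
A3 | alternative 2 | methyl (3R)-3-ethenyl-3-methyl-2-(3,5-dioxohexyl)cyclohex-1-ene-1-carboxylate | COC(=O)C1=C(CCC(=O)CC(C)=O)[C@@](C)(C=C)CCC1
A4 | alternative 2 | methyl 8,13-dioxo-14,15,17,18-tetranorlabd-4-en-19-oate | O=C1CCC2=C(C(=O)OC)CCC[C@]2(C)[C@H]1CCC(C)=O
A5 | alternative 3 | methyl (3R)-2-(3-bromobut-3-en-1-yl)-3-[(1E,4S)-6-(tert-butyldimethylsilyloxy)-4-methylhex-1-en-1-yl]-3-methylcyclohex-1-ene-1-carboxylate | COC(=O)C1=C(CCC(Br)=C)[C@@](C)(/C=C/C[C@H](C)CCO[Si](C)(C)C(C)(C)C)CCC1
A6 | alternative 3 | methyl 15-(tert-butyldimethylsilyloxy)-18-norlabda-4,8(17)-dien-19-oate | C=C1CCC2=C(C(=O)OC)CCC[C@]2(C)[C@H]1CC[C@H](C)CCO[Si](C)(C)C(C)(C)C
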